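**Peak trap.** The trap here was to take a peak for a yield: the midnight run read 25.1% target at 1.00 min but 5.4% at 4.00 min, and the question stood at 6.0 min.

| flask | starting material | first nucleophile | second nucleophile | protic impurity | temperature | remark | time |
|---|---|---|---|---|---|---|---|
| midnight | 0.16 M | 0.24 M | 0.32 M | 0.048 M | −5 °C | run made earlier |  |
| spring | 0.16 M | 0.12 M | 0.32 M | 0.048 M | 6 °C | run made earlier |  |
| dawn | 0.16 M | 0.48 M | 0.32 M | 0.048 M | −5 °C | run made earlier |  |
| maple | 0.16 M (fed, over 5.0 min) | 0.240 M | 0.320 M | 0.0480 M | 0 °C | all else is in the flask from the start; the feed brings no volume worth counting | 6.0 min |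
| ash | 0.16 M (fed, over 5.0 min) | 0.240 M | 0.320 M | 0.0480 M |  | the addition at −20 °C, then warmed to 0 °C; the feed brings no volume worth counting | 6.0 min |
| oak | 0.16 M | 0.240 M | 0.320 M | 0.0480 M | 0 °C | everything together at the start | 6.0 min |
| alder | 0.16 M | 0.240 M (fed, over 5.0 min) | 0.320 M | 0.0480 M | 0 °C | all else is in the flask from the start; the feed brings no volume worth counting | 6.0 min |
| birch | 0.16 M | 0.240 M | 0.320 M | 0.0480 M |  | everything together at the start at −20 °C, warmed to 0 °C at 5.0 min | 6.0 min |

| run | time / min | target / % |
|---|---|---|
| midnight | 0.250 | 14.4 |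
| midnight | 0.417 | 18.7 |
| midnight | 0.667 | 23.4 |
| midnight | 1.00 | 25.1 |
| midnight | 1.50 | 21.4 |
| midnight | 2.50 | 14.0 |
| midnight | 4.00 | 5.4 |
| spring | 0.250 | 9.1 |
| spring | 0.417 | 10.6 |
| spring | 0.667 | 8.7 |
| spring | 1.00 | 6.4 |
| spring | 1.50 | 2.9 |
| spring | 2.50 | 1.9 |
| spring | 4.00 | 0.7 |
| dawn | 0.250 | 22.2 |
| dawn | 0.417 | 31.2 |
| dawn | 0.667 | 35.3 |
| dawn | 1.00 | 32.1 |
| dawn | 1.50 | 27.7 |
| dawn | 2.50 | 16.2 |
| dawn | 4.00 | 9.2 |

(scatter of a reading: 1 percentage point)

- the numbers in the tables scatter by 1 percentage point (one standard deviation)

1. which flask leads in amount of target, in percent of the starting material charged ("all alike" within 1.5 percentage points) (maple / ash / oak / alder / birch / all alike)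
2. how much target is there at the end, in percent of the starting material charged: maple
3. how much target is there at the end, in percent of the starting material charged: ash
4. how much target is there at the end, in percent of the starting material charged: oak
5. how much target is there at the end, in percent of the starting material charged: alder
6. how much target is there at the end, in percent of the starting material charged: birch

**Main step.** Had starting material simply become target, the scale would have topped out at 100%.

**Target loss.** I added the decay next. The midnight tail gave a reading of 0.551 min⁻¹, a half-life of 1.26 min, which was shorter than the time asked. At that reading, I reckoned that target made evenly over 6.0 min kept a share of 29.1%, but target made at the start kept 3.67%. So in this reckoning, even making kept more than making at the start.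

**Capture.** Then I added the competition. I guessed that second nucleophile competed for starting material and also consumed target, though the runs never varied its charge. My zero was a selectivity factor of one, where first nucleophile wins its share of the combined charge, 42.9%. Going from 0.24 M of first nucleophile in the midnight run to 0.48 M in the dawn run raised the highest reading by a factor of 1.41, and the even share predicted 1.40. The even share times the kept share was the standing share, the part of the charge expected as target at the end: 12.5% for ash. The decay read at −5 °C stood in, roughly, for the temperatures of ash.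

**The forecast.** It put ash first at 20%, above my figure, then birch 16%, maple 5.5%, oak 1% and alder 0.1%: “Cold keeps selectivity high, but the last minute at 0 °C burns target.”

**The flask.** Ash led with 15.4%, as forecast, ahead of birch 11.5%, maple 6.27%, alder 0.430% and oak 0.272%.

    starting material ⇌ intermediate (K = 0.0650, k = 0.130 s⁻¹, Ea = 76.0 kJ mol⁻¹, ΔH = −29.0 kJ mol⁻¹)
    first nucleophile + intermediate → target (k = 1.70 L mol⁻¹ s⁻¹, Ea = 48.0 kJ mol⁻¹)
    second nucleophile + intermediate → other capture product (k = 0.590 L mol⁻¹ s⁻¹, Ea = 41.0 kJ mol⁻¹)
    starting material + protic impurity → quenched substrate (k = 0.0570 L mol⁻¹ s⁻¹, Ea = 63.0 kJ mol⁻¹)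
    second nucleophile + target → over-reaction product (k = 0.0920 L mol⁻¹ s⁻¹, Ea = 60.0 kJ mol⁻¹)
    2 starting material → homo dimer (k = 0.0190 L mol⁻¹ s⁻¹, Ea = 60.0 kJ mol⁻¹)
    (constants at 0 °C)

**Neighbour flask.** Ash had stood at 15.4% against my 12.5%. Its neighbour was charged with 0.080 M of second nucleophile, other charges held. The even share became 75.0%. Scaling the decay with that charge stretched the half-life to 5.03 min, so the kept share became 68.1% and the standing share 51.0%. That neighbour gave 48.1% target, with over-reaction product at 15.9% against 36.1% in ash.

Readings and results stem from a simulated flask for an exercise; scatter was added.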